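**Strategy.** The benzofuran is cut at O1–C2 of its furan ring (O1, C2, C3, C3a, C7a): the C7a phenol oxygen is joined oxidatively to the stilbene carbon that already carries the 2,6-diprenylresorcinol ring, so the congested C2–C1′ bond is never made by cross-coupling. One oxidation with PhI(OAc)2 closes the furan ring and aromatises it, with no stereocentre at stake. Its precursor is an (E)-2-hydroxystilbene with a single free phenol (ortho to the alkene, flanked by the C7 prenyl group) and three triisopropylsilyl ethers; it is assembled by Horner–Wadsworth–Emmons olefination of a 2,6-diprenylbenzaldehyde with a benzylphosphonate whose ortho oxygen travels as an allyl ether and is released by Pd(0) just before the oxidation.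

Key step: step 12

Remark on the chemistry (assumption): the target has no stereocentre, its prenyl alkenes are not stereogenic, and the diprenylresorcinol ring is symmetric about the C2–C1′ axis. It is therefore one achiral compound and needs no enantiocontrol. The only stereochemical element in the route is the E alkene of 15–17, which is consumed in step 12. Abbreviations: prenyl = 3-methylbut-2-en-1-yl; TIPS = triisopropylsilyl.

**Route**

Step 1
Reactants: 1 2,4-dihydroxybenzaldehyde; 2 prenyl bromide
Product: 3 2,4-dihydroxy-3-prenylbenzaldehyde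
Conditions: KOH (10% aq.), 0 °C to rt; then dil. HCl to pH 5–6
Reagents that add atoms: none
Why: C-alkylation of the resorcinol phenoxide in water, where solvation of the oxygens disfavours O-alkylation and C3 between the two oxygens is the most nucleophilic carbon; mild acidification should keep the ortho-prenylphenol from closing to a chroman.

Step 2
Reactants: 3 2,4-dihydroxy-3-prenylbenzaldehyde
Product: 4 2-hydroxy-3-prenyl-4-(triisopropylsilyloxy)benzaldehyde
Conditions: TIPSCl (1.05 equiv), imidazole, CH2Cl2, 0 °C to rt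
Reagents that add atoms: triisopropylsilyl chloride, CC(C)[Si](Cl)(C(C)C)C(C)C
Why: Selective silyl ether formation, since the 2-OH is hydrogen-bonded to the formyl group and flanked on both sides while the more acidic 4-OH is exposed.

Step 3
Reactants: 4 2-hydroxy-3-prenyl-4-(triisopropylsilyloxy)benzaldehyde
Product: 5 2-(allyloxy)-3-prenyl-4-(triisopropylsilyloxy)benzaldehyde
Conditions: allyl bromide, K2CO3, DMF, rt
Reagents that add atoms: allyl bromide, C=CCBr
Why: Williamson etherification of the remaining phenol; the allyl group should survive hydride, zinc iodide and HWE base and is later removed by Pd(0) without acid or fluoride, which leaves exactly one free phenol for the key step.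

Step 4
Reactants: 5 2-(allyloxy)-3-prenyl-4-(triisopropylsilyloxy)benzaldehyde
Product: 6 [2-(allyloxy)-3-prenyl-4-(triisopropylsilyloxy)phenyl]methanol
Conditions: NaBH4, MeOH/THF, 0 °C
Reagents that add atoms: none
Why: Borohydride reduction of the aryl aldehyde to the benzylic alcohol, to which silyl ether, allyl ether and prenyl alkene are inert.

Step 5
Reactants: 6 [2-(allyloxy)-3-prenyl-4-(triisopropylsilyloxy)phenyl]methanol
Product: 8 diethyl [2-(allyloxy)-3-prenyl-4-(triisopropylsilyloxy)benzyl]phosphonate, via benzyl diethyl phosphite 7 (not isolated)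
Conditions: P(OEt)3 (3 equiv), ZnI2 (1.5 equiv), THF, reflux
Reagents that add atoms: triethyl phosphite, CCOP(OCC)OCC
Why: Zinc iodide-mediated direct conversion of a benzylic alcohol into its phosphonate, in which transesterification gives phosphite 7 and a Lewis-acid Michaelis–Arbuzov-type P–O to P–C shift at the electron-rich benzylic carbon follows, so that no labile benzylic halide has to be isolated.

Step 6
Reactants: 9 3,5-dimethoxybenzaldehyde
Product: 10 2,6-dibromo-3,5-dimethoxybenzaldehyde
Conditions: Br2 (2.2 equiv), AcOH, rt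
Reagents that add atoms: bromine, BrBr
Why: Twofold electrophilic aromatic bromination, in which C2 and C6 are each para to one methoxy group and ortho to the other while C4 is shielded between the two methoxy groups, and the formyl group should stop the reaction at the dibromide.

Step 7
Reactants: 10 2,6-dibromo-3,5-dimethoxybenzaldehyde
Product: 11 2,6-dibromo-3,5-dihydroxybenzaldehyde
Conditions: BBr3 (3 equiv), CH2Cl2, −78 °C to rt; then H2O
Reagents that add atoms: none
Why: Lewis-acid ether cleavage (BBr3 demethylation), placed before any prenyl group is present so that no acid-labile alkene meets the reagent.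

Step 8
Reactants: 11 2,6-dibromo-3,5-dihydroxybenzaldehyde
Product: 12 2,6-dibromo-3,5-bis(triisopropylsilyloxy)benzaldehyde
Conditions: TIPSCl (2.4 equiv), imidazole, DMF, rt
Reagents that add atoms: triisopropylsilyl chloride, CC(C)[Si](Cl)(C(C)C)C(C)C
Why: Silyl ether formation on two phenols that are acidified by the ortho bromine and flanked on one side only.

Step 9
Reactants: 12 2,6-dibromo-3,5-bis(triisopropylsilyloxy)benzaldehyde; 13 tributyl(prenyl)stannane
Product: 14 2,6-diprenyl-3,5-bis(triisopropylsilyloxy)benzaldehyde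
Conditions: Pd(PPh3)4 (10 mol %), 13 (2.5 equiv), DMF, 100 °C
Reagents that add atoms: none
Why: Twofold Migita–Kosugi–Stille coupling, in which the ortho formyl group assists oxidative addition and reductive elimination from the η3-prenyl–palladium aryl at its unsubstituted terminus should give the linear prenyl groups; fluoride additives are left out to keep the silyl ethers.

Step 10
Reactants: 8 diethyl [2-(allyloxy)-3-prenyl-4-(triisopropylsilyloxy)benzyl]phosphonate; 14 2,6-diprenyl-3,5-bis(triisopropylsilyloxy)benzaldehyde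
Product: 15 (E)-1-[2-(allyloxy)-3-prenyl-4-(triisopropylsilyloxy)phenyl]-2-[2,6-diprenyl-3,5-bis(triisopropylsilyloxy)phenyl]ethene
Conditions: NaH, 15-crown-5 (cat.), THF, 0 °C to rt
Reagents that add atoms: none
Why: Horner–Wadsworth–Emmons olefination of a non-enolisable aldehyde with an electron-rich benzylphosphonate anion, where reversible addition and the bulk of the 2,6-disubstituted ring should give the E alkene.

Step 11
Reactants: 15 (E)-1-[2-(allyloxy)-3-prenyl-4-(triisopropylsilyloxy)phenyl]-2-[2,6-diprenyl-3,5-bis(triisopropylsilyloxy)phenyl]ethene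
Product: 16 (E)-2-{2-[2,6-diprenyl-3,5-bis(triisopropylsilyloxy)phenyl]vinyl}-6-prenyl-5-(triisopropylsilyloxy)phenol
Conditions: Pd(PPh3)4 (5 mol %), morpholine, THF, rt
Reagents that add atoms: none
Why: Tsuji–Trost deallylation, in which Pd(0) ionises the aryl allyl ether to a π-allyl complex that morpholine captures, so the phenol is released under neutral conditions that should touch neither silyl ethers nor prenyl groups.

Step 12
Reactants: 16 (E)-2-{2-[2,6-diprenyl-3,5-bis(triisopropylsilyloxy)phenyl]vinyl}-6-prenyl-5-(triisopropylsilyloxy)phenol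
Product: 18 2-[2,6-diprenyl-3,5-bis(triisopropylsilyloxy)phenyl]-7-prenyl-6-(triisopropylsilyloxy)benzofuran, via aryloxy-λ3-iodane 17 (not isolated)
Conditions: PhI(OAc)2 (1.1 equiv), MeCN/CH2Cl2 (1:1), 0 °C to rt
Reagents that add atoms: none
Why: Ligand exchange at iodine(III) with the only free phenol gives aryloxy-λ3-iodane 17; reductive loss of iodobenzene leaves a phenoxenium (ortho-quinone-methide-type) cation whose charge runs through C3a and C3 to C2, O1 bonds to C2, and loss of the C2 proton aromatises the furan. The closest known reaction type is the iodine(III)-mediated oxidative cyclisation of 2-hydroxystilbenes to 2-arylbenzofurans. The one ring formed (O1–C2–C3–C3a–C7a) closes in a formal 5-endo-trig mode, better described as a 4π electrocyclisation of the 1-oxapentadienyl cation, which is why the endo geometry is no obstacle. No stereocentre is created. The step needs chemoselectivity, first for the phenol over the three prenyl alkenes, secured by silylation of every other oxygen and by the absence of strong acid, and second for O1–C2 closure over proton loss from the C7 prenyl group (chromene) or capture of the C2 cation by a C2′/C6′ prenyl alkene, secured because closure onto the conjugated styrene is intramolecular, needs no base, gives an aromatic ring at once and places the charge at C3 where the C6 silyloxy group para to C3a stabilises it. The silylated product has no free phenol and should therefore resist the slight excess of oxidant.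

Step 13
Reactants: 18 2-[2,6-diprenyl-3,5-bis(triisopropylsilyloxy)phenyl]-7-prenyl-6-(triisopropylsilyloxy)benzofuran
Product: 19 5-[6-hydroxy-7-(3-methylbut-2-en-1-yl)-1-benzofuran-2-yl]-4,6-bis(3-methylbut-2-en-1-yl)benzene-1,3-diol
Conditions: TBAF (3.3 equiv), AcOH (3.3 equiv), THF, 0 °C to rt
Reagents that add atoms: none
Why: Fluoride-induced cleavage of the three aryl silyl ethers, with acetic acid buffering the phenoxides so that the electron-rich triphenol should neither oxidise nor add to its prenyl groups.

**Compound list**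

1 | 2,4-dihydroxybenzaldehyde | O=Cc1ccc(O)cc1O | starting material
2 | prenyl bromide (1-bromo-3-methylbut-2-ene) | CC(C)=CCBr | starting material
3 | 2,4-dihydroxy-3-prenylbenzaldehyde | O=Cc1ccc(O)c(CC=C(C)C)c1O | intermediate
4 | 2-hydroxy-3-prenyl-4-(triisopropylsilyloxy)benzaldehyde | O=Cc1ccc(O[Si](C(C)C)(C(C)C)C(C)C)c(CC=C(C)C)c1O | intermediate
5 | 2-(allyloxy)-3-prenyl-4-(triisopropylsilyloxy)benzaldehyde | C=CCOc1c(C=O)ccc(O[Si](C(C)C)(C(C)C)C(C)C)c1CC=C(C)C | intermediate
6 | [2-(allyloxy)-3-prenyl-4-(triisopropylsilyloxy)phenyl]methanol | C=CCOc1c(CO)ccc(O[Si](C(C)C)(C(C)C)C(C)C)c1CC=C(C)C | intermediate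
7 | [2-(allyloxy)-3-prenyl-4-(triisopropylsilyloxy)benzyl] diethyl phosphite | C=CCOc1c(COP(OCC)OCC)ccc(O[Si](C(C)C)(C(C)C)C(C)C)c1CC=C(C)C | intermediate (not isolated)
8 | diethyl [2-(allyloxy)-3-prenyl-4-(triisopropylsilyloxy)benzyl]phosphonate | C=CCOc1c(CP(=O)(OCC)OCC)ccc(O[Si](C(C)C)(C(C)C)C(C)C)c1CC=C(C)C | intermediate
9 | 3,5-dimethoxybenzaldehyde | COc1cc(C=O)cc(OC)c1 | starting material
10 | 2,6-dibromo-3,5-dimethoxybenzaldehyde | COc1cc(OC)c(Br)c(C=O)c1Br | intermediate
11 | 2,6-dibromo-3,5-dihydroxybenzaldehyde | Oc1cc(O)c(Br)c(C=O)c1Br | intermediate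
12 | 2,6-dibromo-3,5-bis(triisopropylsilyloxy)benzaldehyde | CC(C)[Si](Oc1cc(O[Si](C(C)C)(C(C)C)C(C)C)c(Br)c(C=O)c1Br)(C(C)C)C(C)C | intermediate
13 | tributyl(prenyl)stannane | CCCC[Sn](CCCC)(CCCC)CC=C(C)C | starting material
14 | 2,6-diprenyl-3,5-bis(triisopropylsilyloxy)benzaldehyde | CC(C)=CCc1c(O[Si](C(C)C)(C(C)C)C(C)C)cc(O[Si](C(C)C)(C(C)C)C(C)C)c(CC=C(C)C)c1C=O | intermediate
15 | (E)-1-[2-(allyloxy)-3-prenyl-4-(triisopropylsilyloxy)phenyl]-2-[2,6-diprenyl-3,5-bis(triisopropylsilyloxy)phenyl]ethene | CC(C)=CCc1c(O[Si](C(C)C)(C(C)C)C(C)C)cc(O[Si](C(C)C)(C(C)C)C(C)C)c(CC=C(C)C)c1/C=C/c1ccc(O[Si](C(C)C)(C(C)C)C(C)C)c(CC=C(C)C)c1OCC=C | intermediate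
16 | (E)-2-{2-[2,6-diprenyl-3,5-bis(triisopropylsilyloxy)phenyl]vinyl}-6-prenyl-5-(triisopropylsilyloxy)phenol | CC(C)=CCc1c(O[Si](C(C)C)(C(C)C)C(C)C)cc(O[Si](C(C)C)(C(C)C)C(C)C)c(CC=C(C)C)c1/C=C/c1ccc(O[Si](C(C)C)(C(C)C)C(C)C)c(CC=C(C)C)c1O | intermediate (key-step precursor)
17 | acetoxy(phenyl)-λ3-iodanyl ether of phenol 16 | CC(C)=CCc1c(O[Si](C(C)C)(C(C)C)C(C)C)cc(O[Si](C(C)C)(C(C)C)C(C)C)c(CC=C(C)C)c1/C=C/c1ccc(O[Si](C(C)C)(C(C)C)C(C)C)c(CC=C(C)C)c1O[I](OC(C)=O)c1ccccc1 | intermediate (not isolated)
18 | 2-[2,6-diprenyl-3,5-bis(triisopropylsilyloxy)phenyl]-7-prenyl-6-(triisopropylsilyloxy)benzofuran | CC(C)=CCc1c(O[Si](C(C)C)(C(C)C)C(C)C)cc(O[Si](C(C)C)(C(C)C)C(C)C)c(CC=C(C)C)c1-c1cc2ccc(O[Si](C(C)C)(C(C)C)C(C)C)c(CC=C(C)C)c2o1 | intermediate (key-step product)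
19 | 5-[6-hydroxy-7-(3-methylbut-2-en-1-yl)-1-benzofuran-2-yl]-4,6-bis(3-methylbut-2-en-1-yl)benzene-1,3-diol | CC(C)=CCc1c(O)cc(O)c(CC=C(C)C)c1-c1cc2ccc(O)c(CC=C(C)C)c2o1 | target

**Step count.** Total: 13 steps. Longest linear sequence: 9 steps (steps 1–5, then 10–13); the other branch is steps 6–9 followed by 10–13.

**Steps most likely to fail**

1. Step 12 (key step). The oxidised phenol may not be trapped at C2 fast enough. Proton loss from the C7 prenyl group would then divert it into a chromene, the C2 cation could be captured by a neighbouring prenyl alkene of the aryl ring, or acetate could add at C5 and lead to over-oxidation.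

 The fallback is redox-neutral and replaces the oxidation by cycloisomerisation of an ortho-alkynylphenol. It sets out from alcohol 6 and aldehyde 14 and returns at 18. Appel bromination of 6 (CBr4, PPh3, CH2Cl2, 0 °C) should give 2-(allyloxy)-1-(bromomethyl)-3-prenyl-4-(triisopropylsilyloxy)benzene F1, which is used crude. Displacement with sodium benzenesulfinate (DMF, rt) should give 2-(allyloxy)-1-[(phenylsulfonyl)methyl]-3-prenyl-4-(triisopropylsilyloxy)benzene F2. The lithiated sulfone is then added to aldehyde 14, the alkoxide is phosphorylated with ClP(O)(OEt)2, and excess LiHMDS (THF, −78 °C to rt) effects a double elimination in one pot. This should give 1-[2-(allyloxy)-3-prenyl-4-(triisopropylsilyloxy)phenyl]-2-[2,6-diprenyl-3,5-bis(triisopropylsilyloxy)phenyl]ethyne F3. Deallylation with Pd(PPh3)4 and morpholine, as in step 11, should give 2-{[2,6-diprenyl-3,5-bis(triisopropylsilyloxy)phenyl]ethynyl}-6-prenyl-5-(triisopropylsilyloxy)phenol F4. Catalytic Ph3PAuNTf2 (CH2Cl2, rt) should then close it by 5-endo-dig hydroalkoxylation to benzofuran 18.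

2. Step 9. The γ,γ-disubstituted allylstannane may transmetalate slowly at the doubly flanked C–Br bonds, so the second coupling could stall or protodebromination could compete. Allylic transposition at palladium could also give reverse-prenyl isomers.

 The fallback separates C–C coupling from construction of the trisubstituted alkene. It sets out from dibromide 12 and returns at 14. Stille coupling with allyltributylstannane (Pd(PPh3)4, DMF, 90 °C), which transmetalates faster and has no regiochemical ambiguity, should give 2,6-diallyl-3,5-bis(triisopropylsilyloxy)benzaldehyde F5. Olefin cross-metathesis with 2-methyl-2-butene (Grubbs second-generation catalyst, CH2Cl2, 40 °C) should then convert both allyl groups into prenyl groups and deliver aldehyde 14.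

3. Step 1. The ambident phenoxide may be alkylated at O4 and at C5 as well as at C3, and may be alkylated twice, so that little of the C3 isomer is obtained.

 The fallback fixes the regiochemistry by a sigmatropic shift. It sets out from 1 and returns at 4, bypassing 3. Selective silylation of the 4-OH (TIPSCl, imidazole, CH2Cl2) should give 2-hydroxy-4-(triisopropylsilyloxy)benzaldehyde F6. Allylation (allyl bromide, K2CO3, DMF) should give 2-(allyloxy)-4-(triisopropylsilyloxy)benzaldehyde F7. Aromatic Claisen rearrangement (N,N-diethylaniline, 190 °C) can deliver the allyl group only to C3, the one free ortho position, and should give 3-allyl-2-hydroxy-4-(triisopropylsilyloxy)benzaldehyde F8. Cross-metathesis with 2-methyl-2-butene (Grubbs second-generation catalyst, CH2Cl2, 40 °C) should then give 4.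

Further compounds
F1 | step 12 | 2-(allyloxy)-1-(bromomethyl)-3-prenyl-4-(triisopropylsilyloxy)benzene | C=CCOc1c(CBr)ccc(O[Si](C(C)C)(C(C)C)C(C)C)c1CC=C(C)C
F2 | step 12 | 2-(allyloxy)-1-[(phenylsulfonyl)methyl]-3-prenyl-4-(triisopropylsilyloxy)benzene | C=CCOc1c(CS(=O)(=O)c2ccccc2)ccc(O[Si](C(C)C)(C(C)C)C(C)C)c1CC=C(C)C
F3 | step 12 | 1-[2-(allyloxy)-3-prenyl-4-(triisopropylsilyloxy)phenyl]-2-[2,6-diprenyl-3,5-bis(triisopropylsilyloxy)phenyl]ethyne | CC(C)=CCc1c(O[Si](C(C)C)(C(C)C)C(C)C)cc(O[Si](C(C)C)(C(C)C)C(C)C)c(CC=C(C)C)c1C#Cc1ccc(O[Si](C(C)C)(C(C)C)C(C)C)c(CC=C(C)C)c1OCC=C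
F4 | step 12 | 2-{[2,6-diprenyl-3,5-bis(triisopropylsilyloxy)phenyl]ethynyl}-6-prenyl-5-(triisopropylsilyloxy)phenol | CC(C)=CCc1c(O[Si](C(C)C)(C(C)C)C(C)C)cc(O[Si](C(C)C)(C(C)C)C(C)C)c(CC=C(C)C)c1C#Cc1ccc(O[Si](C(C)C)(C(C)C)C(C)C)c(CC=C(C)C)c1O
F5 | step 9 | 2,6-diallyl-3,5-bis(triisopropylsilyloxy)benzaldehyde | C=CCc1c(O[Si](C(C)C)(C(C)C)C(C)C)cc(O[Si](C(C)C)(C(C)C)C(C)C)c(CC=C)c1C=O
F6 | step 1 | 2-hydroxy-4-(triisopropylsilyloxy)benzaldehyde | O=Cc1ccc(O[Si](C(C)C)(C(C)C)C(C)C)cc1O
F7 | step 1 | 2-(allyloxy)-4-(triisopropylsilyloxy)benzaldehyde | C=CCOc1cc(O[Si](C(C)C)(C(C)C)C(C)C)ccc1C=O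
F8 | step 1 | 3-allyl-2-hydroxy-4-(triisopropylsilyloxy)benzaldehyde | C=CCc1c(O)c(C=O)ccc1O[Si](C(C)C)(C(C)C)C(C)C
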